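**Retrosynthetic overview**
- Atom names: C7 = ketone carbon, C8 = stereocentre, C9 = methyl carbon. The last disconnection is the O–Si bond of a silyl ether on the primary allylic alcohol.
- Key disconnection: the bond between C7 and C1 of the 3,4,5-trimethoxyphenyl ring. This leads back to 3,4,5-trimethoxyphenyllithium and an aryloxy(methyl)ketene, which is released in the flask from a racemic, carbonyl-shielded aryl (BHT) ester. The resulting lithium enolate is protonated enantioselectively at C8 in the same flask, so the step is stereoconvergent.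
- Enabling feature: C8, the only stereocentre, is a C–H carbon between the C7 carbonyl and the ether oxygen to the 2,6-dimethoxyphenyl ring. It can be erased to the sp2 carbon of a ketene and rebuilt by protonation. The small C9 methyl group and the bulky, lithium-binding aryloxy group on C8 should fix one chelated enolate geometry.
- The racemic ester comes from a Suzuki–Miyaura coupling (arene–alkene bond), a Williamson ether synthesis (C8–O bond) and O-acylation of BHT.
- No ring is formed: both benzene rings are bought with their complete oxygen pattern.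

Key step: step 4

Assumption: no validated model predicts which enantiomer of the diol protonates the Si face of C8 in this enolate class. The two forms are equally available, and the route is written for the one that delivers the drawn configuration.

**Step 1**
Reactants: 1 2,6-di-tert-butyl-4-methylphenol (BHT); 2 rac-2-bromopropanoyl bromide
Product: 4 2,6-di-tert-butyl-4-methylphenyl rac-2-bromopropanoate, via lithium phenoxide 3 (not isolated)
Conditions: n-BuLi (1.0 equiv), THF, 0 °C; then 2, 0 °C → rt
Reagents that add atoms: none
Why: O-acylation of a preformed lithium phenoxide by nucleophilic acyl substitution, in which the crowded phenol reacts as its lithium salt with the very reactive acyl bromide as in the standard preparation of hindered aryl propanoates, and no stereocontrol is needed because 4 is used as the racemate.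

**Step 2**
Reactants: 4 2,6-di-tert-butyl-4-methylphenyl rac-2-bromopropanoate; 5 4-bromo-2,6-dimethoxyphenol
Product: 6 2,6-di-tert-butyl-4-methylphenyl rac-2-(4-bromo-2,6-dimethoxyphenoxy)propanoate
Conditions: K2CO3, DMF, rt → 50 °C
Reagents that add atoms: none
Why: Williamson ether synthesis (SN2), in which the α-bromo ester is an activated secondary electrophile, the weakly basic phenoxide of 5 is kept off the ester carbonyl by the two tert-butyl groups, and C8 is formed as the racemate on purpose.

**Step 3**
Reactants: 6 2,6-di-tert-butyl-4-methylphenyl rac-2-(4-bromo-2,6-dimethoxyphenoxy)propanoate; 7 (E)-3-(tert-butyldimethylsilyloxy)prop-1-enylboronic acid pinacol ester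
Product: 8 2,6-di-tert-butyl-4-methylphenyl rac-2-[4-[(E)-3-(tert-butyldimethylsilyloxy)prop-1-enyl]-2,6-dimethoxyphenoxy]propanoate
Conditions: Pd(OAc)2 (cat), SPhos (cat), K3PO4, THF/H2O, 60 °C
Reagents that add atoms: none
Why: Suzuki–Miyaura coupling, in which the unhindered C–Br bond of 6 adds oxidatively to an electron-rich biarylphosphine palladium catalyst, the alkenylboronate transfers its carbon with retention so that the E double bond of 7 is carried over, and the shielded ester and the silyl ether tolerate aqueous phosphate.

**Step 4**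
Reactants: 8 2,6-di-tert-butyl-4-methylphenyl rac-2-[4-[(E)-3-(tert-butyldimethylsilyloxy)prop-1-enyl]-2,6-dimethoxyphenoxy]propanoate; 9 5-bromo-1,2,3-trimethoxybenzene
Product: 14 (R)-2-[4-[(E)-3-(tert-butyldimethylsilyloxy)prop-1-enyl]-2,6-dimethoxyphenoxy]-1-(3,4,5-trimethoxyphenyl)propan-1-one, via aryllithium 10 (not isolated), via ester enolate 11 (not isolated), via ketene 12 (not isolated), via lithium enolate 13 (not isolated)
Conditions: 9 (2.3 equiv), t-BuLi (4.5 equiv), THF, −78 °C; then 8, −78 → −10 °C; recool to −78 °C, TADDOL (1.5 equiv; enantiomer chosen for (R)-14) in THF; then AcOH in THF, −78 °C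
Reagents that add atoms: none
Why: Proposed new method: the first equivalent of 10 can act only as a base on 8 because the two tert-butyl groups close off the ester carbonyl, and above about −20 °C enolate 11 expels the crowded phenoxide (E1cB) to give ketene 12, in which C8 of both enantiomers has become the same sp2 carbon; the second equivalent of 10 then adds to the ketene carbonyl carbon, which forms the aryl–C7 bond and stops at enolate 13, so that no second addition can follow. The closest known reaction types are the release of ketenes from hindered aryl ester enolates with capture by organolithiums to give geometrically defined ketone enolates, the one-pot addition of an organometallic reagent to a ketene followed by enantioselective protonation with a chiral alcohol, and the protonation of amine-free lithium enolates of α-methyl aryl ketones by TADDOL; their merger on an aryloxy-substituted ketene has not been shown. No ring is closed. The organolithium must attack in the plane of the ketene, where the C9 methyl group leaves its side open while the 2,6-dimethoxyaryl group, turned towards the ketene terminus by that geminal methyl group, blocks the other side, so the Z enolate should form with lithium held in a five-membered chelate between the enolate oxygen and the ether oxygen on C8. C8 is the only new stereocentre and is set by reagent control, since lithium-bound TADDOL is to pass its proton to the Si face of C8 of this rigid and geometrically uniform chelate, which gives the R configuration. The step needs proton transfer from the chiral donor alone and no later enolisation, which is secured by the amine-free generation of 13, by a liberated lithium phenoxide too hindered to shuttle protons to carbon at −78 °C, and by the cold acetic acid quench that destroys all alkoxide bases before warming; the silyl ether and the electron-rich styrene double bond are inert to an aryllithium because t-BuLi is used in slight deficit.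

**Step 5**
Reactants: 14 (R)-2-[4-[(E)-3-(tert-butyldimethylsilyloxy)prop-1-enyl]-2,6-dimethoxyphenoxy]-1-(3,4,5-trimethoxyphenyl)propan-1-one
Product: 15 (R)-2-[4-[(E)-3-hydroxyprop-1-enyl]-2,6-dimethoxyphenoxy]-1-(3,4,5-trimethoxyphenyl)propan-1-one
Conditions: HF·pyridine, pyridine, THF, 0 °C
Reagents that add atoms: none
Why: Silyl ether cleavage by fluoride under buffered, weakly acidic conditions, in which formation of the strong Si–F bond removes the primary TBS group at 0 °C, the absence of base avoids enolisation at C8, and the pyridine buffer keeps the medium too weakly acidic to ionise the cinnamyl alcohol.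

**Compound list**
1 | 2,6-di-tert-butyl-4-methylphenol (BHT) | Cc1cc(C(C)(C)C)c(O)c(C(C)(C)C)c1 | starting material
2 | rac-2-bromopropanoyl bromide | CC(Br)C(=O)Br | starting material
3 | lithium 2,6-di-tert-butyl-4-methylphenoxide | [Li]Oc1c(C(C)(C)C)cc(C)cc1C(C)(C)C | intermediate
4 | 2,6-di-tert-butyl-4-methylphenyl rac-2-bromopropanoate | CC(Br)C(=O)Oc1c(C(C)(C)C)cc(C)cc1C(C)(C)C | intermediate
5 | 4-bromo-2,6-dimethoxyphenol | COc1cc(Br)cc(OC)c1O | starting material
6 | 2,6-di-tert-butyl-4-methylphenyl rac-2-(4-bromo-2,6-dimethoxyphenoxy)propanoate | CC(Oc1c(OC)cc(Br)cc1OC)C(=O)Oc1c(C(C)(C)C)cc(C)cc1C(C)(C)C | intermediate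
7 | (E)-3-(tert-butyldimethylsilyloxy)prop-1-enylboronic acid pinacol ester | CC(C)(C)[Si](C)(C)OC/C=C/B1OC(C)(C)C(C)(C)O1 | starting material
8 | 2,6-di-tert-butyl-4-methylphenyl rac-2-[4-[(E)-3-(tert-butyldimethylsilyloxy)prop-1-enyl]-2,6-dimethoxyphenoxy]propanoate | CC(Oc1c(OC)cc(/C=C/CO[Si](C)(C)C(C)(C)C)cc1OC)C(=O)Oc1c(C(C)(C)C)cc(C)cc1C(C)(C)C | intermediate
9 | 5-bromo-1,2,3-trimethoxybenzene | COc1cc(Br)cc(OC)c1OC | starting material
10 | 3,4,5-trimethoxyphenyllithium | [Li]c1cc(OC)c(OC)c(OC)c1 | intermediate
11 | lithium enolate of ester 8 (geometry without consequence) | CC(Oc1c(OC)cc(/C=C/CO[Si](C)(C)C(C)(C)C)cc1OC)=C(O[Li])Oc1c(C(C)(C)C)cc(C)cc1C(C)(C)C | intermediate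
12 | 2-[4-[(E)-3-(tert-butyldimethylsilyloxy)prop-1-enyl]-2,6-dimethoxyphenoxy]prop-1-en-1-one (ketene) | CC(=C=O)Oc1c(OC)cc(/C=C/CO[Si](C)(C)C(C)(C)C)cc1OC | intermediate
13 | (Z)-lithium enolate of ketone 14 (OLi and aryloxy group on the same side) | [Li]O/C(c1cc(OC)c(OC)c(OC)c1)=C(C)\Oc1c(OC)cc(/C=C/CO[Si](C)(C)C(C)(C)C)cc1OC | intermediate
14 | (R)-2-[4-[(E)-3-(tert-butyldimethylsilyloxy)prop-1-enyl]-2,6-dimethoxyphenoxy]-1-(3,4,5-trimethoxyphenyl)propan-1-one | COc1cc(C(=O)[C@@H](C)Oc2c(OC)cc(/C=C/CO[Si](C)(C)C(C)(C)C)cc2OC)cc(OC)c1OC | intermediate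
15 | (R)-2-[4-[(E)-3-hydroxyprop-1-enyl]-2,6-dimethoxyphenoxy]-1-(3,4,5-trimethoxyphenyl)propan-1-one | COc1cc(C(=O)[C@@H](C)Oc2c(OC)cc(/C=C/CO)cc2OC)cc(OC)c1OC | target

**Step count**
- Total step count: 5
- Longest linear sequence: 5 steps (1 → 4 → 6 → 8 → 14 → 15)

**Steps most likely to fail**

**Step 4.**
- Oxygen-directed delivery of the aryllithium could erode the enolate geometry.
- Proton transfer from the diol could be slow or poorly face-selective.
- The ketene could be lost to self-condensation with the ester enolate.
- The fallback uses the chiral pool and known reactions only, sets out from 5 and returns at 14.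
- Suzuki–Miyaura coupling of 5 with 7 gives 4-[(E)-3-(tert-butyldimethylsilyloxy)prop-1-enyl]-2,6-dimethoxyphenol F1.
- Mitsunobu reaction of this phenol with ethyl (S)-lactate (PPh3, DIAD, THF, 0 °C → rt) should give, with inversion, ethyl (R)-2-[4-[(E)-3-(tert-butyldimethylsilyloxy)prop-1-enyl]-2,6-dimethoxyphenoxy]propanoate F2.
- Treatment with MeNH(OMe)·HCl and i-PrMgCl (THF, −20 °C) converts it into (R)-2-[4-[(E)-3-(tert-butyldimethylsilyloxy)prop-1-enyl]-2,6-dimethoxyphenoxy]-N-methoxy-N-methylpropanamide F3.
- Addition of 3,4,5-trimethoxyphenylmagnesium bromide F4, made from 9 and magnesium, at −20 → 0 °C, followed by a cold dilute HCl quench, forms the same aryl–C7 bond through the stable chelated tetrahedral adduct and gives 14.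

**Step 5.**
- Silyl cleavage could be accompanied by partial enolisation at C8 or by ionisation of the electron-rich cinnamyl C–O bond.
- The fallback needs no protecting group, finishes under neutral conditions, sets out from 6 and returns at 15.
- Suzuki–Miyaura coupling of 6 with vinylboronic acid pinacol ester gives 2,6-di-tert-butyl-4-methylphenyl rac-2-(2,6-dimethoxy-4-vinylphenoxy)propanoate F5.
- The sequence of step 4 is run on this ester. It passes through its lithium ester enolate F6, the ketene 2-(2,6-dimethoxy-4-vinylphenoxy)prop-1-en-1-one F7 and the (Z)-lithium ketone enolate F8.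
- The product is (R)-2-(2,6-dimethoxy-4-vinylphenoxy)-1-(3,4,5-trimethoxyphenyl)propan-1-one F9.
- Olefin cross-metathesis of this styrene with (Z)-but-2-ene-1,4-diol (Hoveyda–Grubbs second-generation catalyst, CH2Cl2, 40 °C) should install the E hydroxypropenyl chain directly and give 15.

**Step 2.**
- E2 loss of HBr from the secondary bromide could compete with substitution by the doubly ortho-substituted phenoxide.
- The fallback reverses the order of bond formation (ether first, hindered ester last), sets out from 5 and returns at 6.
- Alkylation of 5 with ethyl 2-bromopropanoate (K2CO3, acetone, reflux) gives ethyl rac-2-(4-bromo-2,6-dimethoxyphenoxy)propanoate F10.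
- Saponification (LiOH, THF/H2O, then acid) gives rac-2-(4-bromo-2,6-dimethoxyphenoxy)propanoic acid F11.
- Oxalyl chloride with catalytic DMF gives rac-2-(4-bromo-2,6-dimethoxyphenoxy)propanoyl chloride F12.
- This chloride acylates lithium phenoxide 3, made from 1 and n-BuLi, to give 6.

**Further compounds**
F1 | step 4 | 4-[(E)-3-(tert-butyldimethylsilyloxy)prop-1-enyl]-2,6-dimethoxyphenol | COc1cc(/C=C/CO[Si](C)(C)C(C)(C)C)cc(OC)c1O
F2 | step 4 | ethyl (R)-2-[4-[(E)-3-(tert-butyldimethylsilyloxy)prop-1-enyl]-2,6-dimethoxyphenoxy]propanoate | CCOC(=O)[C@@H](C)Oc1c(OC)cc(/C=C/CO[Si](C)(C)C(C)(C)C)cc1OC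
F3 | step 4 | (R)-2-[4-[(E)-3-(tert-butyldimethylsilyloxy)prop-1-enyl]-2,6-dimethoxyphenoxy]-N-methoxy-N-methylpropanamide | CON(C)C(=O)[C@@H](C)Oc1c(OC)cc(/C=C/CO[Si](C)(C)C(C)(C)C)cc1OC
F4 | step 4 | 3,4,5-trimethoxyphenylmagnesium bromide | COc1cc([Mg]Br)cc(OC)c1OC
F5 | step 5 | 2,6-di-tert-butyl-4-methylphenyl rac-2-(2,6-dimethoxy-4-vinylphenoxy)propanoate | CC(Oc1c(OC)cc(C=C)cc1OC)C(=O)Oc1c(C(C)(C)C)cc(C)cc1C(C)(C)C
F6 | step 5 | lithium enolate of ester F5 | CC(Oc1c(OC)cc(C=C)cc1OC)=C(O[Li])Oc1c(C(C)(C)C)cc(C)cc1C(C)(C)C
F7 | step 5 | 2-(2,6-dimethoxy-4-vinylphenoxy)prop-1-en-1-one | CC(=C=O)Oc1c(OC)cc(C=C)cc1OC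
F8 | step 5 | (Z)-lithium enolate of ketone F9 | [Li]O/C(c1cc(OC)c(OC)c(OC)c1)=C(C)\Oc1c(OC)cc(C=C)cc1OC
F9 | step 5 | (R)-2-(2,6-dimethoxy-4-vinylphenoxy)-1-(3,4,5-trimethoxyphenyl)propan-1-one | COc1cc(C(=O)[C@@H](C)Oc2c(OC)cc(C=C)cc2OC)cc(OC)c1OC
F10 | step 2 | ethyl rac-2-(4-bromo-2,6-dimethoxyphenoxy)propanoate | CCOC(=O)C(C)Oc1c(OC)cc(Br)cc1OC
F11 | step 2 | rac-2-(4-bromo-2,6-dimethoxyphenoxy)propanoic acid | CC(Oc1c(OC)cc(Br)cc1OC)C(=O)O
F12 | step 2 | rac-2-(4-bromo-2,6-dimethoxyphenoxy)propanoyl chloride | CC(Oc1c(OC)cc(Br)cc1OC)C(=O)Cl
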